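**Retrosynthetic overview**
1. Atoms carry germacrane numbers: C6 lactone carbinol, C7=C11 butenolide alkene, C12 lactone carbonyl, C13 CH2OAc, C8 O-tiglate, C9 OH, C10 CHMe, C1 ketone, C4=C5 ring alkene.
2. Last step: the C1 ketone and the C9 hydroxyl are released together from a C1=N–O–C9 dihydroisoxazole by N–O cleavage.
3. Key step: the C6–C7 bond, the same bond that closes farnesyl diphosphate to the germacrane ring. It is made by Ni/Cr alkenylation of a neral-type Z-enal with a tetrasubstituted (Z)-β-iodoenoate, and the C6 alkoxide then attacks C12 in the same flask.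
4. The acyclic C15 chain comes from a magnesium-directed nitrile oxide cycloaddition (C1–C10 and O–C9) that sets C9 and C10 from C8.
5. Fragments: nerol (C1–C6, C15) and crotonaldehyde + propargyl silyl ether + CO2 (C7–C14). Ring order: temporary dihydroisoxazole, ten-membered carbocycle, butenolide.

Assumption: the SMILES is taken literally (E-tiglate, 4Z ring alkene, 6R,8R,9R,10S).

**Step 1**
Reactants: 1 nerol ((2Z)-3,7-dimethylocta-2,6-dien-1-ol)
Product: 2 neryl tert-butyldimethylsilyl ether
Conditions: TBSCl (1.1 equiv), imidazole (1.5 equiv), CH2Cl2, 0 °C to rt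
Reagents that add atoms: tert-butyldimethylsilyl chloride CC(C)(C)[Si](C)(C)Cl
Why: Standard silyl ether protection masks the C6 hydroxyl against the later magnesium alkoxide and acylation steps and leaves the Z alkene untouched; no stereocentre is formed.

**Step 2**
Reactants: 2 neryl tert-butyldimethylsilyl ether
Product: 4 (4Z)-6-(tert-butyldimethylsilyloxy)-4-methylhex-4-enal oxime, via aldehyde 3 (not isolated)
Conditions: O3 (0.95 equiv), pyridine (3 equiv), CH2Cl2, −78 °C; then NH2OH·HCl (2.5 equiv), MeOH, −78 °C to rt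
Reagents that add atoms: ozone [O-][O+]=O (carbonyl oxygen of 3); hydroxylamine hydrochloride Cl.NO (N–OH of 4)
Why: Chemoselective ozonolysis (Criegee cleavage, with pyridine breaking down the carbonyl oxide) attacks the electron-richer distal alkene because the C4=C5 alkene is deactivated by its allylic oxygen, and oxime condensation follows in the same flask; no stereocentre is formed.

**Step 3**
Reactants: 5 (E)-crotonaldehyde; 6 trimethyl(prop-2-yn-1-yloxy)silane
Product: 8 (4S,5E)-hept-5-en-2-yne-1,4-diol, via silyl ether 7 (not isolated)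
Conditions: (R,R)-ProPhenol (10 mol %), Ph3PO (20 mol %), Me2Zn (3 equiv), 6 (3 equiv), toluene, 0 °C, 48 h; then 1 N HCl, THF, 0 °C, 15 min
Reagents that add atoms: none
Why: Zinc–ProPhenol catalysed asymmetric alkynylation of an enal sets C8, with the dinuclear zinc pocket delivering the alkynyl group to one aldehyde face (the sense is assigned by analogy, to be checked by Mosher analysis, and the antipodal ligand is equally available); the acidic work-up removes the Me3Si group.

**Step 4**
Reactants: 8 (4S,5E)-hept-5-en-2-yne-1,4-diol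
Product: 11 (2Z,4S,5E)-4-hydroxy-2-(hydroxymethyl)-3-iodohepta-2,5-dienoic acid, via titanacyclopropene 9 (not isolated), via oxatitanacycle 10 (not isolated)
Conditions: iPrMgCl (2.0 equiv), Et2O, 0 °C; Ti(OiPr)4 (1.2 equiv), iPrMgCl (2.4 equiv), −78 to −40 °C; CO2 (1 atm), −40 to −20 °C; I2 (1.3 equiv), −78 to 0 °C; 1 N HCl
Reagents that add atoms: carbon dioxide O=C=O; iodine [I][I]; titanium tetraisopropoxide CC(C)O[Ti](OC(C)C)(OC(C)C)OC(C)C (in 9 and 10 only); isopropylmagnesium chloride CC(C)[Mg]Cl (MgCl in 9 and 10 only)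
Why: Kulinkovich–Sato formation of a divalent titanium–alkyne complex is followed by carboxylation and iodinolysis, in which CO2 inserts into the less hindered Ti–C11 bond (CH2O side, not the branched C8 side) and iodine cleaves the remaining Ti–C7 bond with retention; the net syn addition places iodine cis to the carboxyl group (2Z) and C8 is not touched.

**Step 5**
Reactants: 11 (2Z,4S,5E)-4-hydroxy-2-(hydroxymethyl)-3-iodohepta-2,5-dienoic acid
Product: 12 methyl (2Z,4S,5E)-4-hydroxy-2-(hydroxymethyl)-3-iodohepta-2,5-dienoate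
Conditions: MeI (1.5 equiv), KHCO3 (1.5 equiv), DMF, rt
Reagents that add atoms: iodomethane [CH3]I
Why: SN2 alkylation of the carboxylate under weak base esterifies only the acid and leaves both hydroxyls, the alkene geometry and C8 unchanged.

**Step 6**
Reactants: 4 (4Z)-6-(tert-butyldimethylsilyloxy)-4-methylhex-4-enal oxime; 12 methyl (2Z,4S,5E)-4-hydroxy-2-(hydroxymethyl)-3-iodohepta-2,5-dienoate
Product: 15 methyl (2Z,4S)-4-hydroxy-2-(hydroxymethyl)-3-iodo-4-{(4R,5R)-3-[(3Z)-5-(tert-butyldimethylsilyloxy)-3-methylpent-3-en-1-yl]-4-methyl-4,5-dihydroisoxazol-5-yl}but-2-enoate, via hydroximoyl chloride 13 (not isolated), via nitrile oxide 14 (not isolated)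
Conditions: 4 (1.3 equiv), tBuOCl (1.3 equiv), CH2Cl2, −78 °C; transfer into 12, iPrOH (3.3 equiv), EtMgBr (5.3 equiv), CH2Cl2, 0 °C to rt, 12 h
Reagents that add atoms: tert-butyl hypochlorite CC(C)(C)OCl (chlorine of 13 only)
Why: In this Kanemasa hydroxyl-directed nitrile oxide 1,3-dipolar cycloaddition magnesium ties the C8 alkoxide to the dipole oxygen so that O adds to C9 and C1 to C10; suprafacial addition to the E alkene gives the trans C9/C10 pair (anti aldol pattern), the alkoxide-outside, large-group-anti transition state gives the C8/C9 syn diol pattern, and the tetrasubstituted iodoalkene and the C4=C5 alkene are too hindered to react.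

**Step 7**
Reactants: 15 dihydroisoxazole diol; 16 tigloyl chloride ((E)-2-methylbut-2-enoyl chloride)
Product: 18 methyl (2Z,4S)-2-(acetoxymethyl)-3-iodo-4-[(E)-2-methylbut-2-enoyloxy]-4-{(4R,5R)-3-[(3Z)-5-(tert-butyldimethylsilyloxy)-3-methylpent-3-en-1-yl]-4-methyl-4,5-dihydroisoxazol-5-yl}but-2-enoate, via monoacetate 17 (not isolated)
Conditions: Ac2O (1.05 equiv), pyridine, CH2Cl2, −20 to 0 °C; then 16 (3 equiv), DMAP (0.2 equiv), 0 °C to rt
Reagents that add atoms: acetic anhydride CC(=O)OC(C)=O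
Why: Sequential acylation acetylates the unhindered primary C13 hydroxyl first and DMAP-catalysed acyl transfer then esterifies the hindered C8 hydroxyl with retention; C9–O is still locked in the dihydroisoxazole, so the 8,9-diol needs no extra protecting group.

**Step 8**
Reactants: 18 silyl ether with 8-tiglate and 13-acetate
Product: 19 methyl (2Z,4S)-2-(acetoxymethyl)-4-{(4R,5R)-3-[(3Z)-5-hydroxy-3-methylpent-3-en-1-yl]-4-methyl-4,5-dihydroisoxazol-5-yl}-3-iodo-4-[(E)-2-methylbut-2-enoyloxy]but-2-enoate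
Conditions: HF·pyridine, pyridine, THF, 0 °C
Reagents that add atoms: none
Why: Buffered fluoride desilylation frees only the C6 hydroxyl; the esters, the alkenyl iodide and the dihydroisoxazole are inert to it.

**Step 9**
Reactants: 19 allylic alcohol
Product: 20 methyl (2Z,4S)-2-(acetoxymethyl)-3-iodo-4-[(E)-2-methylbut-2-enoyloxy]-4-{(4R,5R)-4-methyl-3-[(3Z)-3-methyl-5-oxopent-3-en-1-yl]-4,5-dihydroisoxazol-5-yl}but-2-enoate
Conditions: TEMPO (10 mol %), PhI(OAc)2 (1.1 equiv), CH2Cl2, rt
Reagents that add atoms: none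
Why: Oxoammonium oxidation (TEMPO/PhI(OAc)2) of the only free alcohol gives the neral-type enal under near-neutral conditions that do not isomerise the Z alkene.

**Step 10**
Reactants: 20 iodo enal
Product: 23 (6R,8R,9R,10R)-13-acetoxy-8-tigloyloxygermacra-4Z,7(11)-dien-12,6-olide still bridged by the C1=N–O–C9 dihydroisoxazole, via alkenylchromium 21 (not isolated), via chromium alkoxide 22 (not isolated)
Conditions: CrCl2 (15 equiv), NiCl2 (2 mol %), DMSO/THF 3:1, slow addition of 20 over 12 h to 0.002 mol/L, 25 °C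
Reagents that add atoms: chromium dichloride Cl[Cr]Cl (chromium and chlorine of 21 and 22 only)
Why: Nozaki–Hiyama–Kishi macrocyclisation is followed by spontaneous lactonisation: zerovalent nickel inserts into the carbon–iodine bond, the ester-chelated alkenylchromium adds only to the aldehyde, and the cis C6 alkoxide expels methoxide from C12; the planar dihydroisoxazole holds C2–C1–C10–C9 anti like the 1(10)-E alkene of the farnesyl precursor, and 6R is expected because H-8 eclipses C7=C11 (A(1,3) strain with CH2OAc, which also keeps the C8–O bond orthogonal to C7–Cr and so disfavours allene formation), the aldehyde oxygen sits on the ester side, and C5 takes the alkene face opposite C9 to avoid a syn-pentane contact.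

**Step 11**
Reactants: 23 bridged macrocyclic butenolide
Product: 25 CNP0281168.1 ((4Z,6R,8R,9R,10S)-13-acetoxy-9-hydroxy-1-oxo-8-tigloyloxygermacra-4,7(11)-dien-12,6-olide), via hydroxy imine 24 (not isolated)
Conditions: Mo(CO)6 (1.2 equiv), MeCN/H2O 15:1, 75 °C, 2 h
Reagents that add atoms: water O
Why: Zerovalent molybdenum reductively cleaves the N–O bond of the dihydroisoxazole and the β-hydroxy imine hydrolyses in situ to the β-hydroxy ketone; esters, butenolide and alkenes are not reduced and C9 and C10 keep their configuration (the C10 descriptor changes to S only through the priority rules).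

**Compound list**
1 | nerol | CC(C)=CCC/C(C)=C\CO | starting material
2 | neryl tert-butyldimethylsilyl ether | CC(C)=CCC/C(C)=C\CO[Si](C)(C)C(C)(C)C | intermediate
3 | (4Z)-6-(tert-butyldimethylsilyloxy)-4-methylhex-4-enal | O=CCC/C(C)=C\CO[Si](C)(C)C(C)(C)C | intermediate
4 | oxime of 3 (E/Z at C=N) | ON=CCC/C(C)=C\CO[Si](C)(C)C(C)(C)C | intermediate
5 | (E)-crotonaldehyde | C/C=C/C=O | starting material
6 | trimethyl(prop-2-yn-1-yloxy)silane | C#CCO[Si](C)(C)C | starting material
7 | (4S,5E)-1-(trimethylsilyloxy)hept-5-en-2-yn-4-ol | C/C=C/[C@H](O)C#CCO[Si](C)(C)C | intermediate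
8 | (4S,5E)-hept-5-en-2-yne-1,4-diol | C/C=C/[C@H](O)C#CCO | intermediate
9 | titanacyclopropene of the bis(chloromagnesium) alkoxide of 8 | C/C=C/[C@H](O[Mg]Cl)C1=C(CO[Mg]Cl)[Ti]1(OC(C)C)OC(C)C | intermediate
10 | oxatitanacyclopentenone after CO2 insertion at C11 | C/C=C/[C@H](O[Mg]Cl)C1=C(CO[Mg]Cl)C(=O)O[Ti]1(OC(C)C)OC(C)C | intermediate
11 | (2Z,4S,5E)-4-hydroxy-2-(hydroxymethyl)-3-iodohepta-2,5-dienoic acid | C/C=C/[C@H](O)/C(=C(\CO)C(=O)O)I | intermediate
12 | methyl ester of 11 | C/C=C/[C@H](O)/C(=C(\CO)C(=O)OC)I | intermediate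
13 | hydroximoyl chloride from 4 | CC(C)(C)[Si](C)(C)OC/C=C(/C)CCC(Cl)=NO | intermediate
14 | nitrile oxide from 13 | CC(C)(C)[Si](C)(C)OC/C=C(/C)CCC#[N+][O-] | intermediate
15 | dihydroisoxazole diol (8S,9R,10R) | CC(C)(C)[Si](C)(C)OC/C=C(/C)CCC1=NO[C@H]([C@@H]1C)[C@H](O)/C(=C(\CO)C(=O)OC)I | intermediate
16 | tigloyl chloride | C/C=C(\C)C(=O)Cl | starting material
17 | 13-monoacetate of 15 | CC(C)(C)[Si](C)(C)OC/C=C(/C)CCC1=NO[C@H]([C@@H]1C)[C@H](O)/C(=C(\COC(C)=O)C(=O)OC)I | intermediate
18 | 8-tiglate 13-acetate silyl ether | CC(C)(C)[Si](C)(C)OC/C=C(/C)CCC1=NO[C@H]([C@@H]1C)[C@H](OC(=O)/C(C)=C/C)/C(=C(\COC(C)=O)C(=O)OC)I | intermediate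
19 | C6 allylic alcohol | OC/C=C(/C)CCC1=NO[C@H]([C@@H]1C)[C@H](OC(=O)/C(C)=C/C)/C(=C(\COC(C)=O)C(=O)OC)I | intermediate
20 | C6 Z-enal | O=C/C=C(/C)CCC1=NO[C@H]([C@@H]1C)[C@H](OC(=O)/C(C)=C/C)/C(=C(\COC(C)=O)C(=O)OC)I | intermediate
21 | C7 alkenylchromium dichloride | O=C/C=C(/C)CCC1=NO[C@H]([C@@H]1C)[C@H](OC(=O)/C(C)=C/C)/C(=C(\COC(C)=O)C(=O)OC)[Cr](Cl)Cl | intermediate
22 | ten-membered C6 chromium alkoxide with the methyl ester intact | C/C=C(\C)C(=O)O[C@@H]1/C(=C(\COC(C)=O)C(=O)OC)[C@H](O[Cr](Cl)Cl)/C=C(/C)CCC2=NO[C@@H]1[C@@H]2C | intermediate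
23 | dihydroisoxazole-bridged macrocyclic butenolide | C/C=C(\C)C(=O)O[C@@H]1C2=C(COC(C)=O)C(=O)O[C@@H]2/C=C(/C)CCC3=NO[C@@H]1[C@@H]3C | intermediate
24 | C1 imine, C9 alcohol | C/C=C(\C)C(=O)O[C@@H]1C2=C(COC(C)=O)C(=O)O[C@@H]2/C=C(/C)CCC(=N)[C@@H](C)[C@H]1O | intermediate
25 | CNP0281168.1 | C/C=C(\C)C(=O)O[C@@H]1C2=C(COC(C)=O)C(=O)O[C@@H]2/C=C(/C)CCC(=O)[C@@H](C)[C@H]1O | target

**Step count**
Total step count: 11. Longest linear sequence: 9 (steps 3 to 11).

**Three steps most likely to fail**

Step 10. Possible causes are strain of the bridged ten-membered ring, slow metalation of the tetrasubstituted iodide, loss of tiglate to an allene, or the wrong C6 epimer.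
Fallback: cyclise the unbridged chain instead. From 18, Mo(CO)6 in wet MeCN opens the dihydroisoxazole first to the open-chain silyl ketol F1. HF·pyridine then gives the ketol diol F2. TEMPO/PhI(OAc)2 oxidises only the primary allylic alcohol to the seco enal F3. The CrCl2/NiCl2 closure of F3 tolerates the ketone and the free hydroxyl and comes back to the route at 25, replacing steps 8 to 11.

Step 4. Possible causes are poor regiochemistry of CO2 insertion or low tolerance of the bis-alkoxide.
Fallback: replace the titanium chemistry by borylation. From 8, Pt(PPh3)4-catalysed syn-diboration with B2pin2 has no regiochemical issue and gives the Z bis(boronate) F4. Oxidative methoxycarbonylation (Pd(OAc)2, PPh3, p-benzoquinone, CO, MeOH) at the less hindered boronate next to CH2OH gives the boryl ester F5. Iododeboronation with NaI and chloramine-T proceeds with retention and comes back to the route at 12.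

Step 6. Possible causes are attack of the magnesium alkoxides on the β-iodoenoate, furoxan formation, or a modest diastereomer ratio.
Fallback: join the fragments before the iodoenoate exists. From 4 and 8, the same magnesium-directed cycloaddition on the enynediol gives the alkynyl dihydroisoxazole F6. Pt(PPh3)4/B2pin2 diboration, which does not touch the N–O bond, gives the bis(boronate) F7. Palladium-catalysed oxidative methoxycarbonylation gives the boryl ester F8. Iododeboronation comes back to the route at 15.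

**Further compounds**
F1 | step 10 | open-chain silyl ketol (8S,9R,10S) | CC(C)(C)[Si](C)(C)OC/C=C(/C)CCC(=O)[C@@H](C)[C@@H](O)[C@H](OC(=O)/C(C)=C/C)/C(=C(\COC(C)=O)C(=O)OC)I
F2 | step 10 | ketol diol | OC/C=C(/C)CCC(=O)[C@@H](C)[C@@H](O)[C@H](OC(=O)/C(C)=C/C)/C(=C(\COC(C)=O)C(=O)OC)I
F3 | step 10 | seco enal | O=C/C=C(/C)CCC(=O)[C@@H](C)[C@@H](O)[C@H](OC(=O)/C(C)=C/C)/C(=C(\COC(C)=O)C(=O)OC)I
F4 | step 4 | Z bis(boronate) of 8 | C/C=C/[C@H](O)/C(=C(\CO)B1OC(C)(C)C(C)(C)O1)B1OC(C)(C)C(C)(C)O1
F5 | step 4 | boryl ester | C/C=C/[C@H](O)/C(=C(\CO)C(=O)OC)B1OC(C)(C)C(C)(C)O1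
F6 | step 6 | alkynyl dihydroisoxazole | CC(C)(C)[Si](C)(C)OC/C=C(/C)CCC1=NO[C@H]([C@@H]1C)[C@H](O)C#CCO
F7 | step 6 | bis(boronate) of F6 | CC(C)(C)[Si](C)(C)OC/C=C(/C)CCC1=NO[C@H]([C@@H]1C)[C@H](O)/C(=C(\CO)B2OC(C)(C)C(C)(C)O2)B2OC(C)(C)C(C)(C)O2
F8 | step 6 | boryl ester from F7 | CC(C)(C)[Si](C)(C)OC/C=C(/C)CCC1=NO[C@H]([C@@H]1C)[C@H](O)/C(=C(\CO)C(=O)OC)B2OC(C)(C)C(C)(C)O2
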